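**Retrosynthetic overview**

- The target is an 8-hydroxy-3,4-dihydroisocoumarin: ring A (benzene, C4a–C8a, OH on C8) fused to ring B (δ-lactone, C1(=O)–O2–C3–C4). C3 is (R) and carries a (Z)-pentadec-6-enyl chain. The last step is only an O-demethylation.
- Ring B is cut at C3–C4 and at O2–C3. C3 is an O-acylated carbinol carbon (a masked aldehyde carbon) and C4 is a benzylic carbon held ortho, through C4a–C8a, to the carboxyl carbon C1 on ring A, whose C=O can chelate a metal on C3. This 1,6-relation of two activated sp3 carbons across the ester makes the closure possible.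
- The precursors are (Z)-hexadec-7-enal (Z-selective Wittig, then partial ester reduction) and 2-(chloromethyl)-6-methoxybenzoyl chloride (ring-opened 7-methoxyphthalide).
- In one pot the acyl chloride adds across the aldehyde C=O (O2–C3), and a chiral nickel catalyst then closes C3–C4 by enantioconvergent reductive coupling, which sets (R)-C3.
- Ring order: ring A is bought; ring B is the only ring formed (step 4).

Key step: step 4

Assumption: the phosphonium salt, the oxo ester and 7-methoxyphthalide are catalogue compounds, and in step 4 the (S,S)-ligand is taken to deliver (R)-C3; its antipode would be used if the sense is the opposite.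

**Step 1**
Reactants: 1 nonyltriphenylphosphonium bromide; 2 methyl 7-oxoheptanoate
Product: 4 methyl (Z)-hexadec-7-enoate, via nonylidenetriphenylphosphorane 3 (not isolated)
Conditions: NaN(SiMe3)2 (1.0 equiv), THF, 0 °C; then 2, −78 °C to rt
Reagents that add atoms: none
Why: Salt-free Wittig olefination of an aliphatic aldehyde with a non-stabilized ylide is kinetically Z-selective, and the ylide should react with the aldehyde far faster than with the methyl ester.

**Step 2**
Reactants: 4 methyl (Z)-hexadec-7-enoate
Product: 6 (Z)-hexadec-7-enal, via aluminium hemiacetal 5 (not isolated)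
Conditions: i-Bu2AlH (1.05 equiv), CH2Cl2, −78 °C; MeOH quench, then aq. potassium sodium tartrate
Reagents that add atoms: none
Why: Partial hydride reduction of a methyl ester with one equivalent of i-Bu2AlH at −78 °C should stop at the tetrahedral aluminium hemiacetal 5, which releases the aldehyde only on aqueous work-up, and the isolated Z-alkene is inert to the hydride.

**Step 3**
Reactants: 7 7-methoxyphthalide (7-methoxy-2-benzofuran-1(3H)-one)
Product: 8 2-(chloromethyl)-6-methoxybenzoyl chloride
Conditions: SOCl2 (3 equiv), BnEt3NCl (2 mol %), BF3·OEt2 (2 mol %), 95 °C; excess SOCl2 distilled off, 8 used crude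
Reagents that add atoms: thionyl chloride, O=S(Cl)Cl
Why: Catalysed ring-opening chlorination of a phthalide with thionyl chloride (the standard route to 2-(chloromethyl)benzoyl chlorides): chloride opens the activated lactone at the benzylic CH2 by SN2 and the carboxyl becomes the acyl chloride, while the aryl methyl ether should be inert.

**Step 4**
Reactants: 8 2-(chloromethyl)-6-methoxybenzoyl chloride; 6 (Z)-hexadec-7-enal
Product: 10 (R)-8-methoxy-3-[(Z)-pentadec-6-en-1-yl]isochroman-1-one, via racemic 1-chloroalkyl ester 9 (not isolated)
Conditions: ZnCl2 (5 mol %), CH2Cl2, 0 °C to rt; then added slowly to NiBr2·DME (10 mol %), (S,S)-2,2'-isopropylidenebis(4-isopropyl-2-oxazoline) (12 mol %), Mn powder (3 equiv), NaI (0.5 equiv), DMA–THF, 0 °C, 0.01 M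
Reagents that add atoms: none
Why: Proposed new method: the acyl chloride first adds across the aldehyde C=O under ZnCl2 catalysis (the known acyl halide–aldehyde addition) to give the racemic 1-chloroalkyl ester 9, in which C3 sits at the aldehyde oxidation level next to O2; a chiral bis(oxazoline)–nickel catalyst, turned over by zerovalent manganese, then inserts into the benzylic C4–Cl bond, abstracts the halogen from C3 to give an α-acyloxyalkyl radical stabilized by O2 that recombines with nickel, and C(sp3)–C(sp3) reductive elimination forms C3–C4. The closest known reaction types are the nickel-catalysed enantioconvergent alkylation of racemic 1-haloalkyl esters by alkylnickel species (intermolecular) and nickel/manganese asymmetric reductive couplings of benzylic chlorides with iodide as co-catalyst; new here is that both electrophilic carbons sit in one molecule, so the coupling closes a ring. Ring B is closed by reductive elimination from a seven-membered nickelacycle (Ni, C4, C4a, C8a, C1, O2, C3), which requires the ester to reach its s-cis rotamer. The C3 stereocentre is set by the chiral ligand on nickel at the radical-capture and reductive-elimination stage, with the C1=O oxygen as second binding point, so both enantiomers of 9 should converge on (R)-10 through the planar C3 radical. The step needs ring closure to win over intermolecular coupling, hydrodehalogenation and β-hydride loss to an enol ester, which the ortho relation of CH2Cl and the carboxyl on ring A and the high dilution should secure. The Z-alkene should stay untouched because no nickel hydride source is present and the C3 radical could reach it only through a slow seven- or eight-membered closure.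

**Step 5**
Reactants: 10 (R)-8-methoxy-3-[(Z)-pentadec-6-en-1-yl]isochroman-1-one
Product: 12 (R)-8-hydroxy-3-[(Z)-pentadec-6-en-1-yl]isochroman-1-one (target), via dichloroboryl ether 11 (not isolated)
Conditions: BCl3 (1 M in CH2Cl2, 1.5 equiv), CH2Cl2, −78 to 0 °C; aq. NaHCO3
Reagents that add atoms: none
Why: Chelation-assisted Lewis-acid demethylation of an aryl methyl ether peri to a carbonyl: BCl3 binds C1=O and the C8 oxygen, chloride removes the methyl group as MeCl, and the lactone, the uninvolved C3 stereocentre and the Z-alkene should survive these mild conditions.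

**Compound list**

1 | nonyltriphenylphosphonium bromide | CCCCCCCCC[P+](c1ccccc1)(c1ccccc1)c1ccccc1.[Br-] | starting material
2 | methyl 7-oxoheptanoate | COC(=O)CCCCCC=O | starting material
3 | nonylidenetriphenylphosphorane (ylide, not isolated) | CCCCCCCCC=P(c1ccccc1)(c1ccccc1)c1ccccc1 | intermediate
4 | methyl (Z)-hexadec-7-enoate | CCCCCCCC/C=C\CCCCCC(=O)OC | intermediate
5 | diisobutylaluminium hemiacetal of 4, O-(diisobutylalumanyl) 1-methoxy-(Z)-hexadec-7-en-1-olate (not isolated) | CCCCCCCC/C=C\CCCCCC(OC)O[Al](CC(C)C)CC(C)C | intermediate
6 | (Z)-hexadec-7-enal | CCCCCCCC/C=C\CCCCCC=O | intermediate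
7 | 7-methoxyphthalide (7-methoxy-2-benzofuran-1(3H)-one) | COc1cccc2COC(=O)c12 | starting material
8 | 2-(chloromethyl)-6-methoxybenzoyl chloride | COc1cccc(CCl)c1C(Cl)=O | intermediate
9 | (±)-(Z)-1-chlorohexadec-7-en-1-yl 2-(chloromethyl)-6-methoxybenzoate (not isolated) | CCCCCCCC/C=C\CCCCCC(Cl)OC(=O)c1c(CCl)cccc1OC | intermediate
10 | (R)-8-methoxy-3-[(Z)-pentadec-6-en-1-yl]isochroman-1-one | CCCCCCCC/C=C\CCCCC[C@@H]1Cc2cccc(OC)c2C(=O)O1 | intermediate
11 | (R)-8-(dichloroboryloxy)-3-[(Z)-pentadec-6-en-1-yl]isochroman-1-one, boron chelated by C1=O (not isolated) | CCCCCCCC/C=C\CCCCC[C@@H]1Cc2cccc(OB(Cl)Cl)c2C(=O)O1 | intermediate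
12 | (R)-8-hydroxy-3-[(Z)-pentadec-6-en-1-yl]isochroman-1-one | CCCCCCCC/C=C\CCCCC[C@@H]1Cc2cccc(O)c2C(=O)O1 | target

**Step count**

Total steps: 5. Longest linear sequence: 4 steps (steps 1, 2, 4, 5); step 3 is a one-step side branch.

**Steps most likely to fail**

1. Step 4 (proposed new method). The ring closure may lose to intermolecular coupling or hydrodehalogenation, because the ester has to reach its s-cis rotamer before the nickelacycle can form. Facial control at the C3 radical may be insufficient. Carbonyl-assisted loss of the benzylic halide may also return the phthalide. The fallback uses known chemistry, sets out from aldehyde 6 and comes back at 10. Corey–Chaykovsky methylenation of 6 (Me3SI, NaH, DMSO–THF) should give racemic 2-[(Z)-pentadec-6-en-1-yl]oxirane F1. Hydrolytic kinetic resolution with (R,R)-(salen)Co(OAc) and 0.55 equiv of water (or the antipodal complex, if the sense is the opposite) should leave (R)-2-[(Z)-pentadec-6-en-1-yl]oxirane F2. Commercial N,N-diethyl-2-methoxybenzamide is ortho-lithiated (s-BuLi, TMEDA, THF, −78 °C) to N,N-diethyl-2-lithio-6-methoxybenzamide F3, which should open F2 at its terminal carbon in the presence of BF3·OEt2 to give N,N-diethyl-2-[(2R,8Z)-2-hydroxyheptadec-8-en-1-yl]-6-methoxybenzamide F4. Heating F4 with p-TsOH in toluene should lactonize it to 10, the C3 configuration being that of the epoxide.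

2. Step 3. The aryl methyl ether may be cleaved in the hot Lewis-acidic medium, or the lactone may reclose on contact with moisture during isolation. The fallback sets out from 7 and comes back at 10. HBr in AcOH at rt should open the lactone of 7 at the benzylic carbon to 2-(bromomethyl)-6-methoxybenzoic acid F5, and oxalyl bromide (cat. DMF, CH2Cl2, 0 °C) should convert it into 2-(bromomethyl)-6-methoxybenzoyl bromide F6. F6 is added to aldehyde 6 (ZnBr2 cat.) to give (±)-(Z)-1-bromohexadec-7-en-1-yl 2-(bromomethyl)-6-methoxybenzoate F7, which is cyclized under the nickel/manganese conditions of step 4 without NaI to 10.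

3. Step 2. The tetrahedral intermediate may collapse before the quench, so that reduction runs past the aldehyde stage. The fallback sets out from 4 and comes back at 6. Full reduction with LiAlH4 (THF, 0 °C) should give (Z)-hexadec-7-en-1-ol F8, and oxidation with Dess–Martin periodinane (CH2Cl2, NaHCO3) should return aldehyde 6 without touching the alkene geometry.

**Further compounds**

F1 | step 4 | racemic 2-[(Z)-pentadec-6-en-1-yl]oxirane | CCCCCCCC/C=C\CCCCCC1CO1
F2 | step 4 | (R)-2-[(Z)-pentadec-6-en-1-yl]oxirane | CCCCCCCC/C=C\CCCCC[C@@H]1CO1
F3 | step 4 | N,N-diethyl-2-lithio-6-methoxybenzamide | [Li]c1cccc(OC)c1C(=O)N(CC)CC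
F4 | step 4 | N,N-diethyl-2-[(2R,8Z)-2-hydroxyheptadec-8-en-1-yl]-6-methoxybenzamide | CCCCCCCC/C=C\CCCCC[C@@H](O)Cc1cccc(OC)c1C(=O)N(CC)CC
F5 | step 3 | 2-(bromomethyl)-6-methoxybenzoic acid | COc1cccc(CBr)c1C(=O)O
F6 | step 3 | 2-(bromomethyl)-6-methoxybenzoyl bromide | COc1cccc(CBr)c1C(Br)=O
F7 | step 3 | (±)-(Z)-1-bromohexadec-7-en-1-yl 2-(bromomethyl)-6-methoxybenzoate | CCCCCCCC/C=C\CCCCCC(Br)OC(=O)c1c(CBr)cccc1OC
F8 | step 2 | (Z)-hexadec-7-en-1-ol | CCCCCCCC/C=C\CCCCCCO
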